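(The numbers in the tables stem from a simulated flask from invented constants; scatter was added.)

Count the partner.

all flasks: racemization catalyst 10 mM; added ligand 13 mM

| charge | left-handed substrate | right-handed substrate | coupling partner | remark | time |
|---|---|---|---|---|---|
| amber | 1 M | 1 M | 2.8 M | run made earlier |  |
| flask | 1.0 M | 1.0 M | 2.00 M |  | 1.0 h |

amber run (percent of the left-handed substrate and right-handed substrate together charged)

| time / min | left-handed product / % | right-handed product / % | left-handed substrate / % |
|---|---|---|---|
| 2.00 | 12.4 | 8.6 | 37.3 |
| 6.00 | 26.5 | 16.6 | 25.5 |
| 10.0 | 30.7 | 20.4 | 22.3 |
| 15.0 | 35.0 | 24.1 | 17.1 |
| 20.0 | 37.8 | 25.7 | 13.2 |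
| 30.0 | 40.0 | 26.7 | 11.6 |
| 40.0 | 42.4 | 30.1 | 13.4 |

(standard deviation of a reading: 1 percentage point)

- coupling partner is single-handed; left-handed substrate and right-handed substrate are mirror images of each other, charged as a racemate, each of them at the stated concentration
- an excess is below zero if the other one leads
- the handed part of coupling partner does not stay in what it makes, so the products of the two hands are mirror images too

1. left-handed product and right-handed product together, in percent of the left-handed substrate and right-handed substrate charged together, at 1.0 h
2. excess of left-handed product over right-handed product in the product at 1.0 h
3. whether the exchange between left-handed substrate and right-handed substrate keeps pace with the reaction: how far the product's excess at 1.0 h gets from its value without exchange to its value with instant exchange (above 80% keeps pace, below 20% hardly takes part, else lags behind)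

1. The amber run looks wrong. It charged 2.8 M of coupling partner against 2.00 M of substrate, both hands together. At 40.0 min its product stands at 72.5%. Subtraction then leaves c(coupling partner) at 1.35 M, more than the 0.550 M of c(substrate). Yet the product gained 22 percentage points between 2.00 min and 6.00 min, and 5.8 points between 30.0 min and 40.0 min.

2. I read this as partner leaving by a side road, where it spends itself on itself. So I ask where the flask must end, with partner used up and substrate still there.

3. I assume the side road's share follows the ratio of c(coupling partner) to c(substrate). Then the substrate left falls exponentially with the partner charged per substrate. I call the exponent per unit of that ratio the reach: ln(substrate charged / substrate left), divided by partner charged per substrate.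

4. Amber charged 1.40 partner per substrate, and its last row gives 0.922. But amber is not at its end there, since it gained 5.8 points in its last interval. So I hold this figure as a low reading of the reach, not as its end value.

5. The new flask charges 1.00. Its 1.0 h is longer than amber's 40.0 min, so I take it as close to its end. From the low reading I reckon 60.2% product, as a low figure.

6. The forecast says 60%, excess 20%, and exchange lags behind. On the slowing it says “one run can't separate these”. My reckoning speaks to the yield and nothing else.

7. The flask gives 64.4%, excess 18.7%, and exchange lags behind, 31% of the way. At 1.00 h the partner, the limiting reagent, is down to 2.46% of its charge, and 0.331 M of self-condensation product stands, two partner in each. Read back, this flask's reach is 1.03, above amber's low reading of 0.922, and my low figure stands 4.2 points below the flask's yield.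

    coupling partner + left-handed substrate → left-handed product (k = 0.00110 M⁻¹ s⁻¹)
    coupling partner + right-handed substrate → right-handed product (k = 6.40 × 10⁻⁴ M⁻¹ s⁻¹)
    left-handed substrate + racemization catalyst ⇌ right-handed substrate + racemization catalyst, rate k3*[racemization catalyst]*[left-handed substrate] forward; the back reaction follows from the equilibrium constant (k = 0.0610 M⁻¹ s⁻¹)
    2 coupling partner → self-condensation product (k = 3.50 × 10⁻⁴ M⁻¹ s⁻¹)
    racemization catalyst + added ligand ⇌ idle complex (K = 180 M⁻¹, k = 0.270 M⁻¹ s⁻¹)

8. With 0.50 M of partner, the same flask has a ratio of 0.250, and amber's low reading of the reach gives 20.6% product, again as a low figure. The computed result is 22.5%.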